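Compound numbers are those of the steps and of the compound list below. Flavone locants are used for rings A and C (O1, C2–C8a) and primed locants for ring B.

## Analysis of the target

Target 22 is a flavone, a 4H-chromen-4-one in which benzo ring A is fused to pyranone ring C and aryl ring B sits on C2; it has no stereocentre, so the whole problem is the placement and differentiation of seven oxygen substituents. Ring A carries OH at C5 and OCH3 at C7 and C8, ring C carries OCH3 at C3, and ring B carries OH at C2' and C4' and OCH3 at C5'. Ring B is at once a resorcinol and a hydroquinone monomethyl ether (C2'–OH para to C5'–OCH3), so strong oxidants would turn it into a quinone. Once the 5-hydroxyl is free, the 5,7,8-pattern of ring A can isomerise to the 5,6,7-pattern in hot strong acid by opening and reclosure of ring C (Wessely–Moser rearrangement), and C2 of the pyranone and anything conjugated to it accept hard nucleophiles. The main difficulty is to leave three hydroxyls free beside four methyl ethers, since only the chelated 5-position could be unmasked selectively from a methyl ether with any confidence. A second difficulty is that the oxygen that becomes O1 must be distinguished from O5, because both sit ortho to C4a. The strategy rests on ring B: C2'–OH is para to C5'–OCH3, C1' (bearing ring C) is ortho to C2', and C3' and C6' carry hydrogen, which is the 4-methoxyphenol with its large substituent ortho to the hydroxyl that forms when a methoxycarbene chromium complex, a terminal alkyne and one CO combine. C4' with its oxygen is then the α-carbon of the alkenyl group on the carbene.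

## Retrosynthetic reasoning

**22 ⇒ 21.** The O5–isopropyl and O4'–tert-butyl bonds are cut. The 2'-hydroxyl is already free in 21, and the other two hydroxyls are held as a secondary and a tertiary alkyl ether. A Lewis acid can ionise these while the four methyl ethers stay, so one dealkylation ends the synthesis.

**21 ⇒ 14 + 19.** Ring B is cut at C5'–C6', C1'–C2' and C2'–C3'. C1' and C6' come from the triple bond of 14. C5' with its methoxy group is the carbene carbon of 19, and C4' (with the tert-butoxy group) and C3' are its alkenyl carbons. C2' and its hydroxyl oxygen come from a carbonyl ligand of 19. This cut is preferred to a biaryl-type C2–C1' cut because it makes ring B with its three oxygens already differentiated: one free, one methyl, one tert-butyl. The forward reaction has to insert the alkyne with the chromonyl group next to the carbonyl-derived carbon and then release the phenol from its metal complex 20 without oxidising it.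

**19 ⇒ 15 + 16.** The bond between the carbene carbon and the alkenyl carbon and the O–CH3 bond are cut. Metalated 15 (17) adds to a carbonyl ligand of 16 and the resulting acyl metalate 18 is O-methylated. One flask delivers the whole C3'–C4'–C5' unit.

**14 ⇒ 13 ⇒ 12 ⇒ 11.** The triple bond is traced to aldehyde 13 by a one-carbon homologation, and 13 to ester 11 through alcohol 12. The ester is chosen as the origin of the C2 substituent because it arrives with ring C in the next disconnection.

**11 ⇒ 8 + 9.** Ring C is cut at C2–C3 and O1–C2. A Claisen condensation of the methoxymethyl ketone 8 with oxalate 9 gives 10 and supplies C2 and the ester. Acid then frees the phenol and closes the ring. This disconnection fixes the protecting groups. The oxygen next to C8 must be the only free phenol when the ring closes, so it carries the acid-labile acetal. O5 must carry a group that survives hot acid, since an acetal there would be lost in the same operation and either oxygen could then become O1. Hence isopropyl on O5.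

**8 ⇒ 5 + 6.** The aryl–carbonyl bond is cut. In 5 the only ring C–H ortho to the acetal oxygen lies between the two differently protected oxygens. Directed metalation to 7 and acylation with amide 6 place the methoxyacetyl group there. Electrophilic acylation would not distinguish the two ring positions reliably.

**5 ⇒ 4 ⇒ 2 ⇒ 1.** Two O-alkylations are removed, and the hydroxyl of 4 is traced to the formyl group of 2 by a peracid oxidation via formate 3. Aldehyde 1 already has the three contiguous oxygens of ring A. Its formyl carbon marks the position of the fourth, which becomes O5, and its free hydroxyl becomes O1.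

## Alternatives that were turned down

**Alternative 1:** Ring C is cut at C4a–C4, C4–C3 and O1–C2. This leads to 3-(benzyloxy)-2-iodo-5,6-dimethoxyphenol A2, 1,5-bis(benzyloxy)-2-ethynyl-4-methoxybenzene A3 and CO. Forward, PdCl2(PPh3)2 in Et2NH under CO would carbonylate the C–I bond of A2, couple the acylpalladium species with A3 and close the pyranone by 6-endo attack of the phenol, giving 5-(benzyloxy)-2-[2,4-bis(benzyloxy)-5-methoxyphenyl]-7,8-dimethoxy-4H-chromen-4-one A1.
- For it: three components are joined in one step, both partners are simple arenes, and this ring closure tolerates electron-rich partners well.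
- Against it: A1 has hydrogen at C3, because a terminal alkyne cannot bring the 3-methoxy group. C3 would have to be oxidised and O-methylated afterwards on an electron-rich flavone. The iodine of A2 sits between two oxygenated carbons, which slows oxidative addition. 5-exo closure to the aurone skeleton competes.
- Comparison: alternative 1 is stronger in convergence and in the reliability of its ring-forming step. The chosen route instead carries the C3 oxygen from the first C–C bond onward and needs no late C–H oxidation.

**Alternative 2:** Ring A is cut at C5–C6. The precursor is racemic methyl 6-[2,4-bis(benzyloxy)-5-methoxyphenyl]-5-methoxy-2-(1-methoxy-2-oxopropyl)-4-oxo-4H-pyran-3-carboxylate A5. Forward, LiN(SiMe3)2 would form the methyl ketone enolate of A5, which attacks the neighbouring ester. The new ring aromatises to 2-[2,4-bis(benzyloxy)-5-methoxyphenyl]-5,7-dihydroxy-3,8-dimethoxy-4H-chromen-4-one A4.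
- For it: ring A is made de novo, so no aromatic substitution has to be directed, and the 5- and 7-hydroxyls differ enough for selective 7-O-methylation.
- Against it: A5 is a fully substituted pyranone whose own synthesis would be longer than the whole ring A/C sequence here. Its most acidic C–H is the side-chain CH between pyranone and ketone, not the methyl group that must react. A4 still needs methylation and debenzylation.
- Comparison: alternative 2 is stronger on one point, the unambiguous placement of ring A oxygens. The chosen route gets the same pattern from a commercial arene and one directed metalation, in far fewer steps.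

**Alternative 3:** Ring C is cut at C4–C4a. The precursor is (E)-3-[3-(benzyloxy)-5,6-dimethoxyphenoxy]-3-[2,4-bis(benzyloxy)-5-methoxyphenyl]-2-methoxyprop-2-enoic acid A7. Forward, (CF3CO)2O would activate the acid of A7 and ring A would attack the acyl carbon through its only free ortho carbon, giving 5-(benzyloxy)-2-[2,4-bis(benzyloxy)-5-methoxyphenyl]-3,7,8-trimethoxy-4H-chromen-4-one A6.
- For it: the attacking carbon is strongly activated, the regiochemistry is unambiguous, and A6 holds all seven oxygens, one hydrogenolysis from the target.
- Against it: the difficulty moves into A7, a tetrasubstituted β-aryloxy-α-methoxyacrylic acid that must have the acid cis to the aryloxy group. It would need O-vinylation of a hindered phenol. Under the acidic activation the double bond can isomerise, after which acylation of ring B to an indenone competes, and benzyl ethers on such electron-rich rings are at risk.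
- Comparison: alternative 3 is stronger in the end-game after its key step. The chosen route offers two key-step partners that are each reachable by standard reactions, so the uncertainty sits in one step rather than in the precursor synthesis.

Key step: step 10

Remark on the chemistry: in complex 20 the Cr(CO)3 fragment is η6-bound to ring B. Its SMILES gives the arene and the Cr(CO)3 fragment as two parts joined by a dot.
Remark on the chemistry: 1, 6, 9, 15 and 16 are taken as purchased.

## Route

Step 1
Reactants: 1 3-hydroxy-4,5-dimethoxybenzaldehyde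
Product: 2 3,4-dimethoxy-5-(methoxymethoxy)benzaldehyde
Conditions: MOMCl, i-Pr2NEt, CH2Cl2, 0 °C to rt
Reagents that add atoms: chloromethyl methyl ether, COCCl
Why: O-alkylation of the phenol with an α-chloro ether; the acetal masks the oxygen that becomes O1 and later directs the ortho-metalation.

Step 2
Reactants: 2 3,4-dimethoxy-5-(methoxymethoxy)benzaldehyde
Product: 4 3,4-dimethoxy-5-(methoxymethoxy)phenol, via aryl formate 3 (not isolated)
Conditions: mCPBA, CH2Cl2, 0 °C to rt; aq. NaHCO3 wash; then K2CO3 (cat.), MeOH, rt
Reagents that add atoms: 3-chloroperoxybenzoic acid, OOC(=O)c1cccc(Cl)c1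
Why: Baeyer–Villiger oxidation in which the electron-rich aryl group (para-methoxy) migrates in preference to hydrogen; base-catalysed methanolysis of the formate then frees the phenol that becomes O5.

Step 3
Reactants: 4 3,4-dimethoxy-5-(methoxymethoxy)phenol
Product: 5 1,2-dimethoxy-3-(methoxymethoxy)-5-(propan-2-yloxy)benzene
Conditions: i-PrBr, K2CO3, DMF, 60 °C
Reagents that add atoms: 2-bromopropane, CC(C)Br
Why: Williamson ether synthesis on the phenoxide; the isopropyl ether withstands organolithium, hydride and hot protic acid but is ionised by BCl3 at the end.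

Step 4
Reactants: 5 1,2-dimethoxy-3-(methoxymethoxy)-5-(propan-2-yloxy)benzene; 6 N,2-dimethoxy-N-methylacetamide
Product: 8 1-[3,4-dimethoxy-2-(methoxymethoxy)-6-(propan-2-yloxy)phenyl]-2-methoxyethan-1-one, via aryllithium 7 (not isolated)
Conditions: n-BuLi, THF, 0 °C; then 6, −78 °C to rt; aq. NH4Cl
Reagents that add atoms: none
Why: Directed ortho-metalation removes the only ring hydrogen ortho to the chelating acetal, which lies between the two protected oxygens; the other ring hydrogen lies between the isopropoxy and a methoxy group, which hold lithium less well. Acylation with the Weinreb amide stops at the ketone because the chelated tetrahedral adduct persists until work-up.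

Step 5
Reactants: 8 1-[3,4-dimethoxy-2-(methoxymethoxy)-6-(propan-2-yloxy)phenyl]-2-methoxyethan-1-one; 9 diethyl oxalate
Product: 11 ethyl 3,7,8-trimethoxy-4-oxo-5-(propan-2-yloxy)-4H-chromene-2-carboxylate, via diketo ester 10 (not isolated)
Conditions: LiN(SiMe3)2, THF, −78 °C; 9, −78 to 0 °C; then conc. HCl, EtOH, 70 °C
Reagents that add atoms: none
Why: Claisen condensation of the lithium enolate at the only enolisable carbon with the very electrophilic oxalate, driven by deprotonation of the doubly activated product. Acid then removes the acetal, the freed phenol adds to the α-keto ester carbonyl and the hemiketal dehydrates to the chromone. Only the oxygen next to C8 can become O1 because the other ortho oxygen stays an isopropyl ether.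

Step 6
Reactants: 11 ethyl 3,7,8-trimethoxy-4-oxo-5-(propan-2-yloxy)-4H-chromene-2-carboxylate
Product: 12 2-(hydroxymethyl)-3,7,8-trimethoxy-5-(propan-2-yloxy)-4H-chromen-4-one
Conditions: NaBH4, MeOH/THF, 0 °C
Reagents that add atoms: none
Why: Chemoselective borohydride reduction: the ester on C2 is activated by the ring oxygen and the 3-methoxy group, whereas the C4 carbonyl is a vinylogous ester further deactivated by the 5-alkoxy group.

Step 7
Reactants: 12 2-(hydroxymethyl)-3,7,8-trimethoxy-5-(propan-2-yloxy)-4H-chromen-4-one
Product: 13 3,7,8-trimethoxy-4-oxo-5-(propan-2-yloxy)-4H-chromene-2-carbaldehyde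
Conditions: Dess–Martin periodinane, CH2Cl2, rt
Reagents that add atoms: none
Why: Dess–Martin oxidation of a primary allylic-type alcohol to the aldehyde under non-nucleophilic conditions that leave the pyranone untouched.

Step 8
Reactants: 13 3,7,8-trimethoxy-4-oxo-5-(propan-2-yloxy)-4H-chromene-2-carbaldehyde
Product: 14 2-ethynyl-3,7,8-trimethoxy-5-(propan-2-yloxy)-4H-chromen-4-one
Conditions: dimethyl (1-diazo-2-oxopropyl)phosphonate, K2CO3, MeOH, 0 °C to rt
Reagents that add atoms: dimethyl (1-diazo-2-oxopropyl)phosphonate, COP(=O)(OC)C(=[N+]=[N-])C(C)=O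
Why: Ohira–Bestmann (Seyferth–Gilbert) homologation: methanolysis frees the diazomethylphosphonate anion, which adds to the aldehyde; loss of phosphate and N2 gives an alkylidene carbene that rearranges by 1,2-hydrogen shift to the terminal alkyne.

Step 9
Reactants: 15 tert-butyl vinyl ether; 16 hexacarbonylchromium Cr(CO)6
Product: 19 pentacarbonyl[(1-tert-butoxyethenyl)(methoxy)methylidene]chromium, via 1-tert-butoxyethenyllithium 17 (not isolated), via lithium acylchromate 18 (not isolated)
Conditions: t-BuLi, THF, −78 to −5 °C; Cr(CO)6, Et2O, 0 °C to rt; then MeOTf, CH2Cl2, 0 °C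
Reagents that add atoms: methyl trifluoromethanesulfonate, COS(=O)(=O)C(F)(F)F
Why: Fischer carbene synthesis: α-deprotonation of the vinyl ether, addition of the vinyllithium to a CO ligand of zerovalent chromium and O-methylation of the acylchromate by a hard methylating agent. Cyclic α-alkoxyalkenyl complexes of this kind are made the same way, and the α-substituent keeps the complex from polymerising as the parent vinyl complex does.

Step 10
Reactants: 14 2-ethynyl-3,7,8-trimethoxy-5-(propan-2-yloxy)-4H-chromen-4-one; 19 pentacarbonyl[(1-tert-butoxyethenyl)(methoxy)methylidene]chromium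
Product: 21 2-(4-tert-butoxy-2-hydroxy-5-methoxyphenyl)-3,7,8-trimethoxy-5-(propan-2-yloxy)-4H-chromen-4-one, via arene Cr(CO)3 complex 20 (not isolated)
Conditions: 19 (1.5 equiv), THF (0.05 M), 50 °C, Ar; then air, Et2O, daylight, rt
Reagents that add atoms: none
Why: Thermal loss of one CO from 19 opens a coordination site for 14, which inserts into the Cr=C bond with its CH terminus bonded to the carbene carbon (C5'–C6'), because the bulky chromonyl group stays away from the methoxy-bearing carbon. Migration of a CO ligand onto the new carbene carbon forms C1'–C2' and gives a chromium-bound dienylketene. Its 6π-electrocyclisation between the ketene carbon and the CH2 terminus of the tert-butoxyvinyl unit forms C2'–C3' and closes ring B as a cyclohexadienone, which tautomerises to the phenol complex 20; air then removes the metal. The closest known reaction type is the Dötz benzannulation of alkenyl(methoxy)carbene chromium complexes with terminal alkynes, including complexes with an alkoxy group on the α-carbon of the alkene. Ring B is thus closed by a formal [3+2+1] assembly ending in a disrotatory 6π ring closure, and no stereocentre is formed. The step needs regioselective insertion, which the single large substituent of the terminal alkyne secures, and phenol formation rather than ring closure without CO, which chromium, an alkenyl carbene and a donor solvent at moderate temperature favour. Air is used for demetalation rather than (NH4)2Ce(NO3)6, which would oxidise the 4-methoxyphenol to a quinone and erase the OH/OCH3 differentiation.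

Step 11
Reactants: 21 2-(4-tert-butoxy-2-hydroxy-5-methoxyphenyl)-3,7,8-trimethoxy-5-(propan-2-yloxy)-4H-chromen-4-one
Product: 22 2-(2,4-dihydroxy-5-methoxyphenyl)-5-hydroxy-3,7,8-trimethoxy-4H-chromen-4-one (5,2',4'-trihydroxy-3,7,8,5'-tetramethoxyflavone)
Conditions: BCl3 (excess), CH2Cl2, −78 to 0 °C; then aq. NaHCO3
Reagents that add atoms: none
Why: Lewis acid ether cleavage: BCl3 ionises the tertiary and the secondary alkyl ether, the latter helped by chelation of boron between O5 and the C4 carbonyl. The four methyl ethers cannot leave as stabilised cations and should persist at this temperature; hydrolysis of the aryl borates on work-up gives 22.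

## Compound list

1 | 3-hydroxy-4,5-dimethoxybenzaldehyde | COc1cc(C=O)cc(O)c1OC | starting material
2 | 3,4-dimethoxy-5-(methoxymethoxy)benzaldehyde | COCOc1cc(C=O)cc(OC)c1OC | intermediate
3 | 3,4-dimethoxy-5-(methoxymethoxy)phenyl formate | COCOc1cc(OC=O)cc(OC)c1OC | intermediate (not isolated)
4 | 3,4-dimethoxy-5-(methoxymethoxy)phenol | COCOc1cc(O)cc(OC)c1OC | intermediate
5 | 1,2-dimethoxy-3-(methoxymethoxy)-5-(propan-2-yloxy)benzene | COCOc1cc(OC(C)C)cc(OC)c1OC | intermediate
6 | N,2-dimethoxy-N-methylacetamide | COCC(=O)N(C)OC | starting material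
7 | [3,4-dimethoxy-2-(methoxymethoxy)-6-(propan-2-yloxy)phenyl]lithium | [Li]c1c(OCOC)c(OC)c(OC)cc1OC(C)C | intermediate (not isolated)
8 | 1-[3,4-dimethoxy-2-(methoxymethoxy)-6-(propan-2-yloxy)phenyl]-2-methoxyethan-1-one | COCC(=O)c1c(OCOC)c(OC)c(OC)cc1OC(C)C | intermediate
9 | diethyl oxalate | CCOC(=O)C(=O)OCC | starting material
10 | ethyl 4-[3,4-dimethoxy-2-(methoxymethoxy)-6-(propan-2-yloxy)phenyl]-3-methoxy-2,4-dioxobutanoate (racemic, enolisable) | CCOC(=O)C(=O)C(OC)C(=O)c1c(OCOC)c(OC)c(OC)cc1OC(C)C | intermediate (not isolated)
11 | ethyl 3,7,8-trimethoxy-4-oxo-5-(propan-2-yloxy)-4H-chromene-2-carboxylate | CCOC(=O)c1oc2c(OC)c(OC)cc(OC(C)C)c2c(=O)c1OC | intermediate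
12 | 2-(hydroxymethyl)-3,7,8-trimethoxy-5-(propan-2-yloxy)-4H-chromen-4-one | OCc1oc2c(OC)c(OC)cc(OC(C)C)c2c(=O)c1OC | intermediate
13 | 3,7,8-trimethoxy-4-oxo-5-(propan-2-yloxy)-4H-chromene-2-carbaldehyde | O=Cc1oc2c(OC)c(OC)cc(OC(C)C)c2c(=O)c1OC | intermediate
14 | 2-ethynyl-3,7,8-trimethoxy-5-(propan-2-yloxy)-4H-chromen-4-one | C#Cc1oc2c(OC)c(OC)cc(OC(C)C)c2c(=O)c1OC | intermediate
15 | tert-butyl vinyl ether | CC(C)(C)OC=C | starting material
16 | hexacarbonylchromium Cr(CO)6 | O=C=[Cr](=C=O)(=C=O)(=C=O)(=C=O)=C=O | starting material
17 | 1-tert-butoxyethenyllithium | [Li]C(=C)OC(C)(C)C | intermediate (not isolated)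
18 | lithium pentacarbonyl(2-tert-butoxyprop-2-enoyl)chromate | [Li+].[O-]C(C(=C)OC(C)(C)C)=[Cr](=C=O)(=C=O)(=C=O)(=C=O)=C=O | intermediate (not isolated)
19 | pentacarbonyl[(1-tert-butoxyethenyl)(methoxy)methylidene]chromium | CC(C)(C)OC(=C)C(OC)=[Cr](=C=O)(=C=O)(=C=O)(=C=O)=C=O | intermediate
20 | tricarbonyl[η6-2-(4-tert-butoxy-2-hydroxy-5-methoxyphenyl)-3,7,8-trimethoxy-5-(propan-2-yloxy)-4H-chromen-4-one]chromium, metal on ring B | COc1cc(-c2oc3c(OC)c(OC)cc(OC(C)C)c3c(=O)c2OC)c(O)cc1OC(C)(C)C.O=C=[Cr](=C=O)=C=O | intermediate (not isolated)
21 | 2-(4-tert-butoxy-2-hydroxy-5-methoxyphenyl)-3,7,8-trimethoxy-5-(propan-2-yloxy)-4H-chromen-4-one | COc1cc(-c2oc3c(OC)c(OC)cc(OC(C)C)c3c(=O)c2OC)c(O)cc1OC(C)(C)C | intermediate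
22 | 2-(2,4-dihydroxy-5-methoxyphenyl)-5-hydroxy-3,7,8-trimethoxy-4H-chromen-4-one | COc1cc(-c2oc3c(OC)c(OC)cc(O)c3c(=O)c2OC)c(O)cc1O | target

## Step count and least certain steps

Total: 11 steps. Longest linear sequence: 10 steps (steps 1 to 8, 10 and 11). Step 9 is a one-step branch that supplies 19.

**Step 10 (key step).** What is most likely to go wrong is slow or misdirected alkyne insertion. The triple bond of 14 is conjugated to the pyranone and is electron-poor. That slows insertion into an electrophilic carbene and opens competing paths: oligomerisation of the terminal alkyne at the metal, uptake of a second alkyne, ring closure without CO insertion, and capture of the vinylcarbene by the C4 carbonyl or the 3-methoxy oxygen. The fallback sets out from 8 and returns at 22; it brings ring B in ready-made and closes ring C by acyl transfer instead. HCl in MeOH removes the acetal of 8 and gives 1-[2-hydroxy-3,4-dimethoxy-6-(propan-2-yloxy)phenyl]-2-methoxyethan-1-one F1. Esterification of F1 with 2,4-bis(benzyloxy)-5-methoxybenzoyl chloride F2 in pyridine gives 2,3-dimethoxy-6-(methoxyacetyl)-5-(propan-2-yloxy)phenyl 2,4-bis(benzyloxy)-5-methoxybenzoate F3. LiN(SiMe3)2 then triggers the Baker–Venkataraman acyl shift of F3 to 1-[2,4-bis(benzyloxy)-5-methoxyphenyl]-3-[2-hydroxy-3,4-dimethoxy-6-(propan-2-yloxy)phenyl]-2-methoxypropane-1,3-dione F4. AcOH with a trace of H2SO4 closes F4 to 2-[2,4-bis(benzyloxy)-5-methoxyphenyl]-3,7,8-trimethoxy-5-(propan-2-yloxy)-4H-chromen-4-one F5. BCl3 with pentamethylbenzene at −78 to 0 °C removes both benzyl groups and the isopropyl group of F5 and gives 22.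

**Step 9.** What is most likely to go wrong is incomplete α-deprotonation of 15, because the bulky tert-butoxy group hinders the pre-coordination that t-BuLi needs and the base then attacks the solvent instead. A second risk is self-condensation of 19 at its unsubstituted alkene terminus on concentration. The fallback sets out from 16 and returns at 22; it changes the oxygen substituent of the carbene and so the protecting group at O4'. The less hindered isopropyl vinyl ether F6 is lithiated, added to 16 and O-methylated in the same three operations, giving pentacarbonyl[(methoxy)(1-(propan-2-yloxy)ethenyl)methylidene]chromium F7. Benzannulation of F7 with 14 as in step 10 gives 2-[2-hydroxy-5-methoxy-4-(propan-2-yloxy)phenyl]-3,7,8-trimethoxy-5-(propan-2-yloxy)-4H-chromen-4-one F8. The BCl3 treatment of step 11 cleaves both isopropyl ethers of F8 and gives 22.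

**Step 8.** What is most likely to go wrong is nucleophilic degradation. Methoxide can add to C2 of the pyranone and open ring C, or add in 1,6-fashion to the new triple bond of 14, which is a vinylogous ynone. The fallback sets out from 13 and returns at 14; it avoids methoxide altogether. Wittig reaction of 13 with the ylide from (bromomethyl)triphenylphosphonium bromide and KOC(CH3)3 at −78 °C gives 2-[(Z)-2-bromoethenyl]-3,7,8-trimethoxy-5-(propan-2-yloxy)-4H-chromen-4-one F9. anti-Dehydrobromination of F9 with Bu4NF·3H2O in DMF, a base of low nucleophilicity, gives 14.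

**Step 5.** What is most likely to go wrong is failure of the intermolecular C-acylation at a hindered, methoxy-bearing enolate carbon (O-acylation, or reversal of the condensation), and retro-Claisen ethanolysis of the tricarbonyl chain of 10 in the hot acidic stage before ring closure. The fallback sets out from 8 and returns at 11; it makes the C–C bond intramolecularly. The acetal of 8 is removed with HCl in MeOH to give the same hydroxy ketone as above, 1-[2-hydroxy-3,4-dimethoxy-6-(propan-2-yloxy)phenyl]-2-methoxyethan-1-one F1. Ethyl chlorooxoacetate F10 in pyridine acylates the phenol of F1 to ethyl 2,3-dimethoxy-6-(methoxyacetyl)-5-(propan-2-yloxy)phenyl oxalate F11. LiN(SiMe3)2 then moves the oxalyl group of F11 to carbon intramolecularly, giving ethyl 4-[2-hydroxy-3,4-dimethoxy-6-(propan-2-yloxy)phenyl]-3-methoxy-2,4-dioxobutanoate F12. HCl in EtOH dehydrates F12 to 11.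

**Step 11.** What is most likely to go wrong is loss of selectivity. Excess BCl3 may also demethylate at O3 (next to the carbonyl) or at O5' (next to the freed 4'-hydroxyl), and the tert-butyl cation set free beside a Lewis acid may alkylate the electron-rich ring B. The fallback sets out from 21 and returns at 22; it removes the two groups one at a time by different mechanisms. CF3CO2H in CH2Cl2 with thioanisole removes only the tert-butyl group of 21 and gives 2-(2,4-dihydroxy-5-methoxyphenyl)-3,7,8-trimethoxy-5-(propan-2-yloxy)-4H-chromen-4-one F13. AlCl3 in MeCN at rt then cleaves the peri isopropyl ether of F13 under chelation control and gives 22.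

## Further compounds

F1 | step 10 | 1-[2-hydroxy-3,4-dimethoxy-6-(propan-2-yloxy)phenyl]-2-methoxyethan-1-one | COCC(=O)c1c(O)c(OC)c(OC)cc1OC(C)C
F2 | step 10 | 2,4-bis(benzyloxy)-5-methoxybenzoyl chloride | COc1cc(C(=O)Cl)c(OCc2ccccc2)cc1OCc1ccccc1
F3 | step 10 | 2,3-dimethoxy-6-(methoxyacetyl)-5-(propan-2-yloxy)phenyl 2,4-bis(benzyloxy)-5-methoxybenzoate | COCC(=O)c1c(OC(=O)c2cc(OC)c(OCc3ccccc3)cc2OCc2ccccc2)c(OC)c(OC)cc1OC(C)C
F4 | step 10 | 1-[2,4-bis(benzyloxy)-5-methoxyphenyl]-3-[2-hydroxy-3,4-dimethoxy-6-(propan-2-yloxy)phenyl]-2-methoxypropane-1,3-dione (racemic, enolisable) | COC(C(=O)c1c(O)c(OC)c(OC)cc1OC(C)C)C(=O)c1cc(OC)c(OCc2ccccc2)cc1OCc1ccccc1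
F5 | step 10 | 2-[2,4-bis(benzyloxy)-5-methoxyphenyl]-3,7,8-trimethoxy-5-(propan-2-yloxy)-4H-chromen-4-one | COc1cc(-c2oc3c(OC)c(OC)cc(OC(C)C)c3c(=O)c2OC)c(OCc2ccccc2)cc1OCc1ccccc1
F6 | step 9 | isopropyl vinyl ether | CC(C)OC=C
F7 | step 9 | pentacarbonyl[(methoxy)(1-(propan-2-yloxy)ethenyl)methylidene]chromium | CC(C)OC(=C)C(OC)=[Cr](=C=O)(=C=O)(=C=O)(=C=O)=C=O
F8 | step 9 | 2-[2-hydroxy-5-methoxy-4-(propan-2-yloxy)phenyl]-3,7,8-trimethoxy-5-(propan-2-yloxy)-4H-chromen-4-one | COc1cc(-c2oc3c(OC)c(OC)cc(OC(C)C)c3c(=O)c2OC)c(O)cc1OC(C)C
F9 | step 8 | 2-[(Z)-2-bromoethenyl]-3,7,8-trimethoxy-5-(propan-2-yloxy)-4H-chromen-4-one | Br/C=C\c1oc2c(OC)c(OC)cc(OC(C)C)c2c(=O)c1OC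
F10 | step 5 | ethyl chlorooxoacetate | CCOC(=O)C(Cl)=O
F11 | step 5 | ethyl 2,3-dimethoxy-6-(methoxyacetyl)-5-(propan-2-yloxy)phenyl oxalate | CCOC(=O)C(=O)Oc1c(C(=O)COC)c(OC(C)C)cc(OC)c1OC
F12 | step 5 | ethyl 4-[2-hydroxy-3,4-dimethoxy-6-(propan-2-yloxy)phenyl]-3-methoxy-2,4-dioxobutanoate (racemic, enolisable) | CCOC(=O)C(=O)C(OC)C(=O)c1c(O)c(OC)c(OC)cc1OC(C)C
F13 | step 11 | 2-(2,4-dihydroxy-5-methoxyphenyl)-3,7,8-trimethoxy-5-(propan-2-yloxy)-4H-chromen-4-one | COc1cc(-c2oc3c(OC)c(OC)cc(OC(C)C)c3c(=O)c2OC)c(O)cc1O
A1 | alternative 1 | 5-(benzyloxy)-2-[2,4-bis(benzyloxy)-5-methoxyphenyl]-7,8-dimethoxy-4H-chromen-4-one | COc1cc(-c2cc(=O)c3c(OCc4ccccc4)cc(OC)c(OC)c3o2)c(OCc2ccccc2)cc1OCc1ccccc1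
A2 | alternative 1 | 3-(benzyloxy)-2-iodo-5,6-dimethoxyphenol | Oc1c(I)c(OCc2ccccc2)cc(OC)c1OC
A3 | alternative 1 | 1,5-bis(benzyloxy)-2-ethynyl-4-methoxybenzene | C#Cc1cc(OC)c(OCc2ccccc2)cc1OCc1ccccc1
A4 | alternative 2 | 2-[2,4-bis(benzyloxy)-5-methoxyphenyl]-5,7-dihydroxy-3,8-dimethoxy-4H-chromen-4-one | COc1cc(-c2oc3c(OC)c(O)cc(O)c3c(=O)c2OC)c(OCc2ccccc2)cc1OCc1ccccc1
A5 | alternative 2 | methyl 6-[2,4-bis(benzyloxy)-5-methoxyphenyl]-5-methoxy-2-(1-methoxy-2-oxopropyl)-4-oxo-4H-pyran-3-carboxylate (racemic) | COC(=O)c1c(C(OC)C(C)=O)oc(-c2cc(OC)c(OCc3ccccc3)cc2OCc2ccccc2)c(OC)c1=O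
A6 | alternative 3 | 5-(benzyloxy)-2-[2,4-bis(benzyloxy)-5-methoxyphenyl]-3,7,8-trimethoxy-4H-chromen-4-one | COc1cc(-c2oc3c(OC)c(OC)cc(OCc4ccccc4)c3c(=O)c2OC)c(OCc2ccccc2)cc1OCc1ccccc1
A7 | alternative 3 | (E)-3-[3-(benzyloxy)-5,6-dimethoxyphenoxy]-3-[2,4-bis(benzyloxy)-5-methoxyphenyl]-2-methoxyprop-2-enoic acid | OC(=O)/C(OC)=C(\Oc1cc(OCc2ccccc2)cc(OC)c1OC)c1cc(OC)c(OCc2ccccc2)cc1OCc1ccccc1
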